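**Plan**

- Retrosynthesis, in order: (a) the seven O–benzyl bonds of a fully benzylated target; (b) in one operation, the O1–C7a and C3–C3a bonds of the coumaranone, which detaches its phloroglucinol ring (ring A) as a 3,5-dialkoxybenzyne from a tertiary α-hydroxy methyl ester; (c) the C8–C(quaternary) bond and the 7-O–C(ketal) bond of the dihydrofuran, which leads back to a 7-OH-free protected kaempferol and an aryl vicinal tricarbonyl ester.
- Forward: kaempferol is converted into its 3,5,4'-tribenzyl ether; a Friedel–Crafts hydroxyalkylation/hemiketalization closes the dihydrofuran ring; the hemiketal is locked as a benzyl ketal; the aryne annulation closes the furanone ring, attaches ring A and completes the spiro centre; hydrogenolysis frees all seven hydroxyls.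
- Enabling feature: the spiro carbon C2 carries O1 and the C3 carbonyl, which end on the adjacent carbons C7a and C3a of ring A, and the C4 oxygen of ring A lies ortho to C3a. This is the O–C–C(=O) unit and the polarity pattern that a 3-alkoxyaryne accepts: O-nucleophile at the aryne carbon meta to the alkoxy group, carbanion ortho to it, ester as internal acyl acceptor.
- Stereochemistry: the quaternary carbon is set by catalyst control in the Friedel–Crafts step and none of its bonds is broken afterwards; the hemiketal carbon settles by ring–chain equilibration.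

Key step: step 12

Remark: the hemiketal carbon can epimerize through the ring-opened hydroxy ketone, so the (R) arrangement of the target (hemiketal OH cis to the coumaranone carbonyl) is assumed to be the thermodynamically preferred one; the ketal-bearing intermediates are drawn with the same relative configuration, and their epimers at that carbon would converge on the same target in the last step.

**Route**

Step 1
Reactants: 1 kaempferol
Product: 2 3,5,7,4'-tetra-O-acetylkaempferol
Conditions: Ac2O, pyridine, DMAP (cat.), rt
Reagents that add atoms: acetic anhydride, CC(=O)OC(C)=O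
Why: Exhaustive O-acetylation of a polyphenol (the chelated 5-OH reacts under DMAP catalysis), which sets up the reactivity order of the four oxygens used in step 2.

Step 2
Reactants: 2 3,5,7,4'-tetra-O-acetylkaempferol
Product: 3 7-O-allyl-3,5,4'-tri-O-acetylkaempferol
Conditions: allyl bromide, K2CO3, KI (cat.), acetone, reflux
Reagents that add atoms: allyl bromide, C=CCBr
Why: Selective alkylative deacetylation of a flavonol peracetate: the acetate of the most acidic phenol (7-OH) is cleaved first by carbonate and the phenoxide is alkylated in situ, a known way to single out the 7-oxygen.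

Step 3
Reactants: 3 7-O-allyl-3,5,4'-tri-O-acetylkaempferol
Product: 5 7-O-allyl-3,5,4'-tri-O-benzylkaempferol, via 7-O-allylkaempferol 4 (not isolated)
Conditions: K2CO3, MeOH/THF, rt; evaporate; then BnBr (excess), K2CO3, DMF, 70 °C
Reagents that add atoms: benzyl bromide, BrCc1ccccc1
Why: Base-catalysed methanolysis of the three aryl acetates followed by Williamson benzylation; heating with excess BnBr should also alkylate the hydrogen-bonded 5-OH, and the allyl ether is inert.

Step 4
Reactants: 5 7-O-allyl-3,5,4'-tri-O-benzylkaempferol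
Product: 6 3,5,4'-tri-O-benzylkaempferol (7-OH free)
Conditions: Pd(PPh3)4 (cat.), morpholine, THF, rt
Reagents that add atoms: none
Why: Tsuji–Trost deallylation (π-allyl palladium formation from the aryl allyl ether, capture of the allyl unit by morpholine) should free only the 7-OH and leave the benzyl ethers untouched.

Step 5
Reactants: 7 4-(benzyloxy)benzoic acid; 8 methyl (triphenylphosphoranylidene)acetate
Product: 9 methyl 3-[4-(benzyloxy)phenyl]-3-oxo-2-(triphenylphosphoranylidene)propanoate
Conditions: EDCI·HCl, DMAP (cat.), CH2Cl2, 0 °C → rt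
Reagents that add atoms: none
Why: C-Acylation of a stabilized phosphorus ylide by a carbodiimide-activated acid (Wasserman acyl ylide synthesis); the ylide carbon is the only nucleophile present.

Step 6
Reactants: 9 methyl 3-[4-(benzyloxy)phenyl]-3-oxo-2-(triphenylphosphoranylidene)propanoate
Product: 10 methyl 3-[4-(benzyloxy)phenyl]-2,3-dioxopropanoate
Conditions: dimethyldioxirane (2.2 equiv, acetone solution), CH2Cl2, −78 → 0 °C; short silica plug; toluene azeotrope, stored over 4 Å MS
Reagents that add atoms: dimethyldioxirane, CC1(C)OO1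
Why: Oxidative cleavage of the C=P bond of an acyl ylide to the central ketone (Wasserman vicinal tricarbonyl synthesis) under neutral, anhydrous conditions that should spare the benzyl ether and the arene.

Step 7
Reactants: 6 3,5,4'-tri-O-benzylkaempferol; 10 methyl 3-[4-(benzyloxy)phenyl]-2,3-dioxopropanoate
Product: 12 methyl (8R,9R)-3,5-bis(benzyloxy)-2,8-bis[4-(benzyloxy)phenyl]-8,9-dihydroxy-4-oxo-8,9-dihydro-4H-furo[2,3-h]chromene-9-carboxylate, via open-chain Friedel–Crafts adduct 11 (not isolated)
Conditions: quinidine- or quinine-derived 3,5-bis(trifluoromethyl)phenyl squaramide (10 mol %; whichever gives (R)-11), 4 Å MS, CH2Cl2, −20 °C → rt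
Reagents that add atoms: none
Why: Organocatalytic enantioselective ortho-Friedel–Crafts hydroxyalkylation of a phenol with an activated ketone: the quinuclidine nitrogen engages the acidic 7-OH and the squaramide N–H bonds bind the 1,2-dicarbonyl unit of 10, so that C8 (ortho to 7-OH and O1, para to 5-OBn, less hindered than C6, the site also taken in Claisen and Mannich reactions of 7-hydroxy-5-alkoxyflavones) should attack one face of the most electrophilic central carbonyl and set the (R)-carbinol under catalyst control (the pseudoenantiomer with this sense of induction is to be chosen by trial), after which the 7-OH closes onto the aryl ketone (5-exo-trig) to the hemiketal, whose configuration is thermodynamic.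

Step 8
Reactants: 12 hemiketal ester
Product: 13 methyl (8R,9R)-3,5,8-tris(benzyloxy)-2,8-bis[4-(benzyloxy)phenyl]-9-hydroxy-4-oxo-8,9-dihydro-4H-furo[2,3-h]chromene-9-carboxylate
Conditions: BnOH (10 equiv), PPTS (cat.), 4 Å MS, CH2Cl2, rt
Reagents that add atoms: benzyl alcohol, OCc1ccccc1
Why: Acid-catalysed exchange of the hemiketal OH (Fischer-glycosidation type, through the oxocarbenium ion stabilized by the ring oxygen and the 4-benzyloxyphenyl group) locks the masked aryl ketone and the 7-oxygen as a benzyl ketal removable in step 13, while the carbinol next to the ester should not ionize; the ketal configuration is thermodynamic and either epimer serves.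

Step 9
Reactants: 14 3,5-bis(benzyloxy)phenol
Product: 15 3,5-bis(benzyloxy)-2-bromophenol
Conditions: NBS, i-Pr2NH (cat.), CH2Cl2, −78 → 0 °C
Reagents that add atoms: N-bromosuccinimide, O=C1CCC(=O)N1Br
Why: Amine-catalysed ortho-selective electrophilic bromination of a phenol (bromine delivered by hydrogen bonding to the OH), expected at the position between OH and OBn in preference to the hindered one between two OBn groups.

Step 10
Reactants: 15 3,5-bis(benzyloxy)-2-bromophenol
Product: 16 [3,5-bis(benzyloxy)-2-bromophenoxy]trimethylsilane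
Conditions: HMDS, THF, 70 °C; concentrate
Reagents that add atoms: hexamethyldisilazane, C[Si](C)(C)N[Si](C)(C)C
Why: O-Silylation of the phenol by HMDS with loss of ammonia places silicon for the migration in step 11.

Step 11
Reactants: 16 [3,5-bis(benzyloxy)-2-bromophenoxy]trimethylsilane
Product: 19 3,5-bis(benzyloxy)-2-(trimethylsilyl)phenyl trifluoromethanesulfonate, via aryllithium 17 (not isolated), via lithium phenoxide 18 (not isolated)
Conditions: n-BuLi, THF, −100 → −78 °C; then Tf2O, −100 → −78 °C
Reagents that add atoms: trifluoromethanesulfonic anhydride, O=S(=O)(OS(=O)(=O)C(F)(F)F)C(F)(F)F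
Why: Bromine–lithium exchange, anionic 1,3-O→C silyl shift (retro-Brook rearrangement) and triflation of the resulting phenoxide form the standard entry to ortho-silylaryl triflates; exchange at −100 °C should outrun attack on the benzyl ethers.

Step 12
Reactants: 13 benzyl ketal α-hydroxy ester; 19 3,5-bis(benzyloxy)-2-(trimethylsilyl)phenyl trifluoromethanesulfonate
Product: 23 hepta-O-benzyl ether of the target, via sodium alkoxide 20 (not isolated), via benzyne 21 (not isolated), via aryl carbanion 22 (not isolated)
Conditions: NaH (1.1 equiv), THF, 0 °C; then 19 (2 equiv, slow addition), CsF, 18-crown-6, THF, 0 °C → rt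
Reagents that add atoms: none
Why: Proposed new method: fluoride releases aryne 21 from 19, the tertiary sodium alkoxide 20 adds to the aryne carbon meta to the 3-benzyloxy group, and the aryl carbanion 22, thereby placed ortho to that benzyloxy group, attacks the methyl ester and expels methoxide, so that the O1–C7a and C3–C3a bonds form in one operation. The closest known reaction type is the annulation of arynes with methyl salicylates to xanthones (O-arylation followed by intramolecular acyl substitution by the aryl anion); the extension proposed here is to a tertiary aliphatic α-hydroxy ester, which should give a benzofuran-3(2H)-one instead of a xanthone. The furanone ring closes in the 5-exo-trig mode. No stereocentre is created: the configuration of the quaternary carbon set in step 7 is retained because none of its four bonds is broken (its descriptor changes from R to S only through the priority rules), and the ketal carbon is untouched. The step needs regioselective attack on the unsymmetrical aryne, which the inductively withdrawing 3-benzyloxy group should secure through the known distortion of 3-alkoxyarynes, and it needs the alkoxide to be the only nucleophile and the ester the only acyl acceptor within reach, which full O-benzylation and the ketal lock on the aryl ketone secure. Cyclization is expected to outrun protonation of the carbanion because the preformed alkoxide leaves no proton source in THF.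

Step 13
Reactants: 23 hepta-O-benzyl ether of the target
Product: 24 CNP0283000.1 (target)
Conditions: H2 (1 atm), Pd/C, THF/EtOAc, rt; filtration; reversed-phase chromatography
Reagents that add atoms: none
Why: Hydrogenolysis of six aryl benzyl ethers and the benzyl ketal at their unhindered O–CH2Ph bonds; the two benzylic C–O bonds at fully substituted carbons and the flavonol double bond are expected to react far more slowly, and the liberated hemiketal should equilibrate by ring–chain tautomerism to the (R) configuration.

**Compound list**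

1 | kaempferol | O=c1c(O)c(-c2ccc(O)cc2)oc2cc(O)cc(O)c12 | starting material
2 | 3,5,7,4'-tetra-O-acetylkaempferol | O=c1c(OC(C)=O)c(-c2ccc(OC(C)=O)cc2)oc2cc(OC(C)=O)cc(OC(C)=O)c12 | intermediate
3 | 7-O-allyl-3,5,4'-tri-O-acetylkaempferol | O=c1c(OC(C)=O)c(-c2ccc(OC(C)=O)cc2)oc2cc(OCC=C)cc(OC(C)=O)c12 | intermediate
4 | 7-O-allylkaempferol (not isolated) | O=c1c(O)c(-c2ccc(O)cc2)oc2cc(OCC=C)cc(O)c12 | intermediate
5 | 7-O-allyl-3,5,4'-tri-O-benzylkaempferol | O=c1c(OCc2ccccc2)c(-c2ccc(OCc3ccccc3)cc2)oc2cc(OCC=C)cc(OCc3ccccc3)c12 | intermediate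
6 | 3,5,4'-tri-O-benzylkaempferol: 3,5-bis(benzyloxy)-2-[4-(benzyloxy)phenyl]-7-hydroxy-4H-chromen-4-one | O=c1c(OCc2ccccc2)c(-c2ccc(OCc3ccccc3)cc2)oc2cc(O)cc(OCc3ccccc3)c12 | intermediate
7 | 4-(benzyloxy)benzoic acid | OC(=O)c1ccc(OCc2ccccc2)cc1 | starting material
8 | methyl (triphenylphosphoranylidene)acetate | COC(=O)C=P(c1ccccc1)(c1ccccc1)c1ccccc1 | starting material
9 | methyl 3-[4-(benzyloxy)phenyl]-3-oxo-2-(triphenylphosphoranylidene)propanoate | COC(=O)C(C(=O)c1ccc(OCc2ccccc2)cc1)=P(c1ccccc1)(c1ccccc1)c1ccccc1 | intermediate
10 | methyl 3-[4-(benzyloxy)phenyl]-2,3-dioxopropanoate | COC(=O)C(=O)C(=O)c1ccc(OCc2ccccc2)cc1 | intermediate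
11 | methyl (2R)-2-{3,5-bis(benzyloxy)-2-[4-(benzyloxy)phenyl]-7-hydroxy-4-oxo-4H-chromen-8-yl}-3-[4-(benzyloxy)phenyl]-2-hydroxy-3-oxopropanoate (open-chain adduct, not isolated) | COC(=O)[C@](O)(C(=O)c1ccc(OCc5ccccc5)cc1)c1c(O)cc(OCc5ccccc5)c2c(=O)c(OCc5ccccc5)c(-c3ccc(OCc5ccccc5)cc3)oc12 | intermediate
12 | methyl (8R,9R)-3,5-bis(benzyloxy)-2,8-bis[4-(benzyloxy)phenyl]-8,9-dihydroxy-4-oxo-8,9-dihydro-4H-furo[2,3-h]chromene-9-carboxylate (hemiketal) | COC(=O)[C@@]1(O)c2c(cc(OCc5ccccc5)c3c(=O)c(OCc5ccccc5)c(-c4ccc(OCc5ccccc5)cc4)oc23)O[C@]1(O)c1ccc(OCc5ccccc5)cc1 | intermediate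
13 | methyl (8R,9R)-3,5,8-tris(benzyloxy)-2,8-bis[4-(benzyloxy)phenyl]-9-hydroxy-4-oxo-8,9-dihydro-4H-furo[2,3-h]chromene-9-carboxylate (benzyl ketal) | COC(=O)[C@@]1(O)c2c(cc(OCc5ccccc5)c3c(=O)c(OCc5ccccc5)c(-c4ccc(OCc5ccccc5)cc4)oc23)O[C@]1(OCc5ccccc5)c1ccc(OCc5ccccc5)cc1 | intermediate
14 | 3,5-bis(benzyloxy)phenol | Oc1cc(OCc2ccccc2)cc(OCc2ccccc2)c1 | starting material
15 | 3,5-bis(benzyloxy)-2-bromophenol | Oc1cc(OCc2ccccc2)cc(OCc2ccccc2)c1Br | intermediate
16 | [3,5-bis(benzyloxy)-2-bromophenoxy]trimethylsilane | C[Si](C)(C)Oc1cc(OCc2ccccc2)cc(OCc2ccccc2)c1Br | intermediate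
17 | [2,4-bis(benzyloxy)-6-(trimethylsilyloxy)phenyl]lithium (not isolated) | [Li]c1c(O[Si](C)(C)C)cc(OCc2ccccc2)cc1OCc1ccccc1 | intermediate
18 | lithium 3,5-bis(benzyloxy)-2-(trimethylsilyl)phenoxide (not isolated) | [Li+].[O-]c1cc(OCc2ccccc2)cc(OCc2ccccc2)c1[Si](C)(C)C | intermediate
19 | 3,5-bis(benzyloxy)-2-(trimethylsilyl)phenyl trifluoromethanesulfonate | C[Si](C)(C)c1c(OS(=O)(=O)C(F)(F)F)cc(OCc2ccccc2)cc1OCc1ccccc1 | intermediate
20 | sodium alkoxide of 13 (9-olate, 8R,9R; not isolated) | [Na+].COC(=O)[C@@]1([O-])c2c(cc(OCc5ccccc5)c3c(=O)c(OCc5ccccc5)c(-c4ccc(OCc5ccccc5)cc4)oc23)O[C@]1(OCc5ccccc5)c1ccc(OCc5ccccc5)cc1 | intermediate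
21 | 3,5-bis(benzyloxy)benzyne (not isolated) | C1#CC(OCc2ccccc2)=CC(OCc2ccccc2)=C1 | intermediate
22 | aryl carbanion (sodium salt): 9-O-[3,5-bis(benzyloxy)phenyl] ether of 13 with the negative charge on the ring carbon between the ether oxygen and a benzyloxy group (8R,9R; not isolated) | [Na+].COC(=O)[C@@]1(Oc6cc(OCc5ccccc5)cc(OCc5ccccc5)[c-]6)c2c(cc(OCc5ccccc5)c3c(=O)c(OCc5ccccc5)c(-c4ccc(OCc5ccccc5)cc4)oc23)O[C@]1(OCc5ccccc5)c1ccc(OCc5ccccc5)cc1 | intermediate
23 | (2S,8'R)-3',4,5',6,8'-pentakis(benzyloxy)-2',8'-bis[4-(benzyloxy)phenyl]-3H,4'H,8'H-spiro[1-benzofuran-2,9'-furo[2,3-h]chromene]-3,4'-dione (hepta-O-benzyl ether of the target) | O=C1c2c(OCc5ccccc5)cc(OCc5ccccc5)cc2O[C@@]12c1c(cc(OCc5ccccc5)c3c(=O)c(OCc5ccccc5)c(-c4ccc(OCc5ccccc5)cc4)oc13)O[C@]2(OCc5ccccc5)c1ccc(OCc5ccccc5)cc1 | intermediate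
24 | CNP0283000.1: (2S,8'R)-3',4,5',6,8'-pentahydroxy-2',8'-bis(4-hydroxyphenyl)-3H,4'H,8'H-spiro[1-benzofuran-2,9'-furo[2,3-h]chromene]-3,4'-dione | O=C1c2c(O)cc(O)cc2O[C@@]12c1c(cc(O)c3c(=O)c(O)c(-c4ccc(O)cc4)oc13)O[C@]2(O)c1ccc(O)cc1 | target

**Totals**

Total step count: 13. Longest linear sequence: 8 steps (steps 1, 2, 3, 4, 7, 8, 12, 13).

**Steps most likely to fail**

Step 12 (proposed new method). The hindered tertiary alkoxide may add to the aryne too slowly, so that the aryne is consumed by methoxide, fluoride or itself. The aryl carbanion may also be protonated before it closes, or the alkoxide may trigger opening of the neighbouring ketal. The fallback uses known chemistry, sets out from 13 and returns at 23. 5-Fluororesorcinol is benzylated (BnBr, K2CO3, DMF) to 1,3-bis(benzyloxy)-5-fluorobenzene F1. Ortho-lithiation between fluorine and a benzyloxy group (n-BuLi, THF, −78 °C) gives [2,4-bis(benzyloxy)-6-fluorophenyl]lithium F2. F2 is added at −78 °C to the methyl ester of 13 (2.2 equiv; the first equivalent deprotonates the carbinol). The chelated tetrahedral intermediate should collapse on work-up to the 2-fluoroaryl ketone F3, and a second addition is blocked by the doubly ortho-substituted aryl group. K2CO3 in DMF at 60 °C then closes the furanone ring by intramolecular SNAr, the tertiary alkoxide displacing the fluoride ortho to the ketone, to give 23.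

Step 7. Facial discrimination on the central carbonyl may be poor, or the weakly nucleophilic flavonol phenol may react sluggishly under the bifunctional catalyst. The fallback gives up asymmetric catalysis for resolution; it sets out from 6 and 10 and returns at 13. The Friedel–Crafts/hemiketalization is run with an achiral amine base (Et3N, CH2Cl2, rt) to give the racemic hemiketal F4. F4 is ketalized as in step 8 to the racemic benzyl ketal F5. The enantiomers of F5 are separated by preparative chromatography on a chiral stationary phase (amylose tris(3,5-dimethylphenylcarbamate)), and the (8R,9R) enantiomer is 13.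

Step 8. The oxocarbenium ion may undergo a 1,2-shift of the ester or aryl group from the adjacent carbinol carbon (semipinacol pathway), or the exchange may stop short. The fallback sets out from 12 and returns at 13 with no new compound (F0). It forms the other bond of the ketal: the hemiketal oxygen is alkylated with BnBr and Ag2O in CH2Cl2 at rt (Purdie-type alkylation of the more acidic hemiketal OH), so that no cation is generated at the ketal carbon and the hindered, ester-flanked carbinol should stay free.

**Further compounds**

F1 | step 12 | 1,3-bis(benzyloxy)-5-fluorobenzene | Fc1cc(OCc2ccccc2)cc(OCc2ccccc2)c1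
F2 | step 12 | [2,4-bis(benzyloxy)-6-fluorophenyl]lithium | [Li]c1c(F)cc(OCc2ccccc2)cc1OCc1ccccc1
F3 | step 12 | (8R,9S)-3,5,8-tris(benzyloxy)-9-[2,4-bis(benzyloxy)-6-fluorobenzoyl]-2,8-bis[4-(benzyloxy)phenyl]-9-hydroxy-8,9-dihydro-4H-furo[2,3-h]chromen-4-one | O=C(c1c(F)cc(OCc5ccccc5)cc1OCc5ccccc5)[C@@]1(O)c2c(cc(OCc5ccccc5)c3c(=O)c(OCc5ccccc5)c(-c4ccc(OCc5ccccc5)cc4)oc23)O[C@]1(OCc5ccccc5)c1ccc(OCc5ccccc5)cc1
F4 | step 7 | racemic 12 (racemic hemiketal ester) | COC(=O)C1(O)c2c(cc(OCc5ccccc5)c3c(=O)c(OCc5ccccc5)c(-c4ccc(OCc5ccccc5)cc4)oc23)OC1(O)c1ccc(OCc5ccccc5)cc1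
F5 | step 7 | racemic 13 (racemic benzyl ketal ester) | COC(=O)C1(O)c2c(cc(OCc5ccccc5)c3c(=O)c(OCc5ccccc5)c(-c4ccc(OCc5ccccc5)cc4)oc23)OC1(OCc5ccccc5)c1ccc(OCc5ccccc5)cc1
F0 | step 8 | none | none
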